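At late times the south-east run reads 34 % at 2.00 min and 35 % at 5.00 min, a difference inside the scatter of 2 percentage points, so I read its last reading as a plateau.

| flask | starting material | coupling partner | second substrate | remark | time |
|---|---|---|---|---|---|
| south-west | 17 mM | 35 mM | 175 mM | run made earlier |  |
| south-east | 48 mM | 35 mM | 175 mM | run made earlier |  |
| east | 35 mM | 12 mM | 175 mM | run made earlier |  |
| delta | 35 mM | 35.0 mM | 175 mM |  | 10 min |
| beta | 12 mM | 8.00 mM | 500 mM |  | 10 min |

| run | time / min | target / % |
|---|---|---|
| south-west | 0.417 | 23 |
| south-west | 1.00 | 36 |
| south-west | 2.00 | 45 |
| south-west | 5.00 | 42 |
| south-east | 0.417 | 20 |
| south-east | 1.00 | 35 |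
| south-east | 2.00 | 34 |
| south-east | 5.00 | 35 |
| east | 0.667 | 10 |
| east | 2.00 | 16 |
| east | 3.00 | 15 |
| east | 5.00 | 15 |

(readings scatter by 2 percentage points)



1. the flask that ends with the higher amount of target, in percent of the starting material charged, or "neither" when 2 percentage points or less lies between them (delta / beta / neither)
2. final target, as a percentage of the starting material charged, in delta
3. final target, as a percentage of the starting material charged, in beta

I take the main step first: starting material + coupling partner → target. In the south-east run the coupling partner is then the limiting reagent, and the target can reach 72.9 % of the starting material, more than the run reads. So I add one process, a first-order loss of coupling partner, with [second substrate] frozen at its charge (pseudo-first-order). With T the final target in mM, the charge of coupling partner equals T + K ln(charged [starting material] / (charged [starting material] − T)).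

Solved for K, the plateaus give 42.2 mM in the south-east run, 41.5 mM in the east run and 48.4 mM in the south-west run, from its last two readings. I carry their mean, 44.0 mM, as the loss constant: the loss rate constant over the coupling rate constant, so the [starting material] at which coupling and loss share the coupling partner equally. The share reaching target is [starting material] / ([starting material] + K).

For delta I freeze [starting material] at its charge and get 15.5 mM of target. Refrozen halfway down that fall, it gives 13.4 mM, or 38.2 %. Now the rest: second substrate was never varied in the runs. With K unchanged, beta gives 14.3 %. If second substrate removes the coupling partner, K in beta scales to 126 mM and beta gives 5.80 %. I commit to the scaled value, so delta ends higher.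

The forecast names delta, with 39 % in delta and 7 % in beta, from the exact relation at K near 43 mM, so its delta differs from mine: “I lean towards the competitor reading”.

The flask gives delta: 41.3 % in delta and 5.89 % in beta.

    second substrate + coupling partner → second product (k = 2.40 M⁻¹ min⁻¹)
    starting material + second substrate → cross product (k = 3.70 M⁻¹ min⁻¹)
    coupling partner ⇌ dormant form (K = 7.30, k = 0.0600 min⁻¹)
    starting material + coupling partner → target (k = 25.0 M⁻¹ min⁻¹)

The forecast stands, and second substrate does remove coupling partner. It also takes starting material: at 10.0 min, delta holds 58.5 % of its charged starting material as cross product, with 0.155 % left. In the neighbour of delta charged with 300 mM of second substrate, K scales to 75.5 mM. Freezing at the charge gives 11.1 mM, and refreezing halfway gives 28.1 %. That neighbour ends at 30.3 % target.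

The numbers in the tables stem from a simulated flask from invented constants; noise was put on by code.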